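**Retrosynthetic overview**

1. The target comes from a bicyclic lactone by oxidation of the C14 allylic alcohol and removal of the C15 silyl group.
2. Key step: an acyclic ω-formyl (Z)-2-(bromomethyl)enoate closes the ten-membered carbocycle by intramolecular allylation (C6–C7, first ring), and the resulting syn hydroxy ester closes the γ-lactone (O6–C12, second ring) in the same operation.
3. The allylic bromide comes from a C7 aldehyde and methyl propiolate (vinylalumination, then SN2' bromination); the C8 stereocentre comes from (R)-glycidol.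
4. Both ring-cis trisubstituted alkenes are set acyclically by two E-selective Horner–Wadsworth–Emmons reactions: C4=C5 from a phosphonoacetate and glyoxal monoacetal, C1=C10 from an α-phosphono-γ-lactone.

Assumption: atom labels C1–C15 follow germacrane numbering (C6 lactone carbinol, C7 ring-fusion CH, C8 ester carbinol, C11–C13 acrylate carbons, C14 formyl carbon, C15 hydroxymethyl carbon); the target is taken as (6S,7R,8S) with both ring alkenes ring-cis (E by CIP), as the SMILES states.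

**Route**

Step 1
Reactants: 1 triethyl phosphonoacetate; 2 acrylonitrile
Product: 3 ethyl 4-cyano-2-(diethoxyphosphoryl)butanoate (racemic)
Conditions: NaOEt (5 mol%), EtOH, 0 °C to rt (1 in excess)
Reagents that add atoms: none
Why: Michael addition of the stabilised phosphonate anion to acrylonitrile installs C1–C3 with the nitrile as masked C1 aldehyde; no lasting stereocentre.

Step 2
Reactants: 3 ethyl 4-cyano-2-(diethoxyphosphoryl)butanoate; 4 2,2-dimethoxyacetaldehyde (60 wt% in water)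
Product: 5 ethyl (2E)-2-(2-cyanoethyl)-4,4-dimethoxybut-2-enoate
Conditions: K2CO3 (aq.), THF, rt
Reagents that add atoms: none
Why: Horner–Wadsworth–Emmons olefination of the α-branched phosphonate gives the E-enoate (ester trans to the acetal carbon), which fixes the ring-cis C4=C5 geometry (C3 cis to C6).

Step 3
Reactants: 5 ethyl (2E)-2-(2-cyanoethyl)-4,4-dimethoxybut-2-enoate
Product: 6 (4E)-4-(hydroxymethyl)-6,6-dimethoxyhex-4-enal (in equilibrium with its six-membered lactol)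
Conditions: i-Bu2AlH (3.5 equiv), CH2Cl2, −78 °C; aq. KNaC4H4O6
Reagents that add atoms: water, O
Why: One-pot hydride reduction of the conjugated ester to the C15 allylic alcohol and of the nitrile to the aldimine, which hydrolyses on work-up to the C1 aldehyde; the alkene geometry is untouched.

Step 4
Reactants: 7 (R)-glycidol
Product: 8 triethyl{[(2S)-oxiran-2-yl]methoxy}silane
Conditions: Et3SiCl, imidazole, CH2Cl2, 0 °C
Reagents that add atoms: chlorotriethylsilane, CC[Si](Cl)(CC)CC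
Why: O-silylation of the primary alcohol; the stereocentre is untouched (the descriptor changes from R to S only through CIP priorities).

Step 5
Reactants: 8 triethyl{[(2S)-oxiran-2-yl]methoxy}silane; 1 triethyl phosphonoacetate
Product: 9 diethyl [(5S)-2-oxo-5-{[(triethylsilyl)oxy]methyl}oxolan-3-yl]phosphonate (C3 epimers)
Conditions: NaH, DME, 0 °C; then 8, 80 °C; aq. NH4Cl
Reagents that add atoms: none
Why: Epoxide opening by the phosphonoacetate anion at the terminal carbon followed by lactonisation gives the α-phosphono-γ-lactone; the C8 carbinol centre is carried over unchanged from 8.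

Step 6
Reactants: 9 diethyl [(5S)-2-oxo-5-{[(triethylsilyl)oxy]methyl}oxolan-3-yl]phosphonate; 6 (4E)-4-(hydroxymethyl)-6,6-dimethoxyhex-4-enal
Product: 10 (3E,5S)-3-[(4E)-4-(hydroxymethyl)-6,6-dimethoxyhex-4-en-1-ylidene]-5-{[(triethylsilyl)oxy]methyl}oxolan-2-one
Conditions: LiCl, DBU, MeCN, 0 °C to rt
Reagents that add atoms: none
Why: Masamune–Roush Horner–Wadsworth–Emmons olefination (the lactol reacts through its open aldehyde form) gives the E-alkylidene lactone with the chain trans to the lactone carbonyl, fixing the ring-cis C1=C10 geometry (C2 cis to C9).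

Step 7
Reactants: 10 (3E,5S)-3-[(4E)-4-(hydroxymethyl)-6,6-dimethoxyhex-4-en-1-ylidene]-5-{[(triethylsilyl)oxy]methyl}oxolan-2-one
Product: 11 (3E,5S)-3-[(4E)-4-({[tert-butyl(diphenyl)silyl]oxy}methyl)-6,6-dimethoxyhex-4-en-1-ylidene]-5-{[(triethylsilyl)oxy]methyl}oxolan-2-one
Conditions: t-BuPh2SiCl, imidazole, DMF, rt
Reagents that add atoms: tert-butyl(chloro)diphenylsilane, CC(C)(C)[Si](Cl)(c1ccccc1)c1ccccc1
Why: Silyl protection of the C15 allylic alcohol so that it stays distinct from the C14 alcohol released in the next step.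

Step 8
Reactants: 11 (3E,5S)-3-[(4E)-4-({[tert-butyl(diphenyl)silyl]oxy}methyl)-6,6-dimethoxyhex-4-en-1-ylidene]-5-{[(triethylsilyl)oxy]methyl}oxolan-2-one
Product: 12 (2S,4E,8E)-8-({[tert-butyl(diphenyl)silyl]oxy}methyl)-4-(hydroxymethyl)-10,10-dimethoxy-1-[(triethylsilyl)oxy]deca-4,8-dien-2-ol
Conditions: i-Bu2AlH (3 equiv), CH2Cl2, −78 to 0 °C; aq. KNaC4H4O6
Reagents that add atoms: none
Why: 1,2-Reduction of the unsaturated lactone to the primary allylic alcohol (C14) and the secondary alcohol (C8); no stereocentre or alkene is affected.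

Step 9
Reactants: 12 (2S,4E,8E)-8-({[tert-butyl(diphenyl)silyl]oxy}methyl)-4-(hydroxymethyl)-10,10-dimethoxy-1-[(triethylsilyl)oxy]deca-4,8-dien-2-ol; 13 3-methylbutanoyl chloride
Product: 15 (2S,4E,8E)-4-({[tert-butyl(dimethyl)silyl]oxy}methyl)-8-({[tert-butyl(diphenyl)silyl]oxy}methyl)-10,10-dimethoxy-1-[(triethylsilyl)oxy]deca-4,8-dien-2-yl 3-methylbutanoate, via mono-TBS ether 14 (not isolated)
Conditions: t-BuMe2SiCl (1.05 equiv), imidazole, CH2Cl2, −20 °C; then 13, pyridine, DMAP, 0 °C to rt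
Reagents that add atoms: tert-butyl(chloro)dimethylsilane, CC(C)(C)[Si](C)(C)Cl
Why: Selective silylation of the primary allylic alcohol, then DMAP-catalysed esterification of the remaining secondary C8 alcohol with retention of configuration.

Step 10
Reactants: 15 (2S,4E,8E)-4-({[tert-butyl(dimethyl)silyl]oxy}methyl)-8-({[tert-butyl(diphenyl)silyl]oxy}methyl)-10,10-dimethoxy-1-[(triethylsilyl)oxy]deca-4,8-dien-2-yl 3-methylbutanoate
Product: 16 (2S,4E,8E)-4-({[tert-butyl(dimethyl)silyl]oxy}methyl)-8-({[tert-butyl(diphenyl)silyl]oxy}methyl)-10,10-dimethoxy-1-oxodeca-4,8-dien-2-yl 3-methylbutanoate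
Conditions: (COCl)2, DMSO, CH2Cl2, −78 °C; i-Pr2NEt, −78 to −30 °C
Reagents that add atoms: none
Why: Swern oxidation that cleaves and oxidises only the primary triethylsilyl ether, giving the C7 aldehyde without passing through a free 1,2-hydroxy ester; low temperature and a hindered base protect the C8 centre.

Step 11
Reactants: 16 (2S,4E,8E)-4-({[tert-butyl(dimethyl)silyl]oxy}methyl)-8-({[tert-butyl(diphenyl)silyl]oxy}methyl)-10,10-dimethoxy-1-oxodeca-4,8-dien-2-yl 3-methylbutanoate; 17 methyl propiolate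
Product: 19 methyl (4S,6E,10E)-6-({[tert-butyl(dimethyl)silyl]oxy}methyl)-10-({[tert-butyl(diphenyl)silyl]oxy}methyl)-3-hydroxy-12,12-dimethoxy-2-methylidene-4-[(3-methylbutanoyl)oxy]dodeca-6,10-dienoate (C3 epimers), via vinylalane 18 (not isolated)
Conditions: 17, i-Bu2AlH, NMO, THF, 0 °C; then 16, 0 °C; aq. KNaC4H4O6
Reagents that add atoms: none
Why: Vinylalumination (a Morita–Baylis–Hillman equivalent): conjugate hydroalumination of the propiolate gives the α-aluminio acrylate, which adds to the aldehyde under non-basic conditions; the new C7 carbinol centre is erased in the next step.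

Step 12
Reactants: 19 methyl (4S,6E,10E)-6-({[tert-butyl(dimethyl)silyl]oxy}methyl)-10-({[tert-butyl(diphenyl)silyl]oxy}methyl)-3-hydroxy-12,12-dimethoxy-2-methylidene-4-[(3-methylbutanoyl)oxy]dodeca-6,10-dienoate
Product: 20 methyl (2Z,4S,6E,10E)-2-(bromomethyl)-6-({[tert-butyl(dimethyl)silyl]oxy}methyl)-10-({[tert-butyl(diphenyl)silyl]oxy}methyl)-12,12-dimethoxy-4-[(3-methylbutanoyl)oxy]dodeca-2,6,10-trienoate
Conditions: NBS, Me2S, CH2Cl2, 0 °C
Reagents that add atoms: N-bromosuccinimide, O=C1CCC(=O)N1Br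
Why: Corey–Kim-type bromination with SN2' allylic transposition gives the thermodynamically preferred Z-2-(bromomethyl)enoate (CH2Br cis to C8).

Step 13 (key step)
Reactants: 20 methyl (2Z,4S,6E,10E)-2-(bromomethyl)-6-({[tert-butyl(dimethyl)silyl]oxy}methyl)-10-({[tert-butyl(diphenyl)silyl]oxy}methyl)-12,12-dimethoxy-4-[(3-methylbutanoyl)oxy]dodeca-2,6,10-trienoate
Product: 23 (3aR,4S,6E,10E,11aS)-10-({[tert-butyl(diphenyl)silyl]oxy}methyl)-6-(hydroxymethyl)-3-methylidene-2-oxo-2,3,3a,4,5,8,9,11a-octahydrocyclodeca[b]furan-4-yl 3-methylbutanoate, via formyl bromide 21 (not isolated), via cyclised hydroxy ester 22 (not isolated)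
Conditions: 1 M HCl, THF, 0 °C to rt; then NaOAc to pH 5, dilute to 2 mM (THF/H2O 4:1), In powder, rt then 40 °C
Reagents that add atoms: water, O
Why: Acid unmasks the C6 aldehyde and the C14 alcohol, then an intramolecular Barbier allylation through a Zimmerman–Traxler chair closes the ten-membered ring (the Z-allylindium gives the 6,7-syn adduct; the C8 centre is expected to set the face with H8 in the allyl plane to avoid allylic 1,3-strain, the ester anti to the forming bond and the C9 tether on the aldehyde side, hence 6S,7R) and the syn γ-hydroxy ester lactonises in the same pot to the cis-fused α-methylene lactone.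

Step 14
Reactants: 23 (3aR,4S,6E,10E,11aS)-10-({[tert-butyl(diphenyl)silyl]oxy}methyl)-6-(hydroxymethyl)-3-methylidene-2-oxo-2,3,3a,4,5,8,9,11a-octahydrocyclodeca[b]furan-4-yl 3-methylbutanoate
Product: 24 (3aR,4S,6E,10E,11aS)-10-({[tert-butyl(diphenyl)silyl]oxy}methyl)-6-formyl-3-methylidene-2-oxo-2,3,3a,4,5,8,9,11a-octahydrocyclodeca[b]furan-4-yl 3-methylbutanoate
Conditions: MnO2, CH2Cl2, rt
Reagents that add atoms: none
Why: Allylic oxidation with MnO2 converts only the free primary allylic alcohol (C14) into the enal; the C15 oxygen is silylated and no stereocentre is touched.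

Step 15
Reactants: 24 (3aR,4S,6E,10E,11aS)-10-({[tert-butyl(diphenyl)silyl]oxy}methyl)-6-formyl-3-methylidene-2-oxo-2,3,3a,4,5,8,9,11a-octahydrocyclodeca[b]furan-4-yl 3-methylbutanoate
Product: 25 (3aR,4S,6E,10E,11aS)-6-formyl-10-(hydroxymethyl)-3-methylidene-2-oxo-2,3,3a,4,5,8,9,11a-octahydrocyclodeca[b]furan-4-yl 3-methylbutanoate (target)
Conditions: HF·pyridine, pyridine, THF, 0 °C to rt
Reagents that add atoms: none
Why: Fluoride-mediated desilylation under buffered, non-basic conditions that spare the enal, the ester and the α-methylene lactone.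

**Compound list**

1 | triethyl phosphonoacetate | CCOC(=O)CP(=O)(OCC)OCC | starting material
2 | acrylonitrile | C=CC#N | starting material
3 | ethyl 4-cyano-2-(diethoxyphosphoryl)butanoate (racemic) | CCOC(=O)C(CCC#N)P(=O)(OCC)OCC | intermediate
4 | 2,2-dimethoxyacetaldehyde | COC(OC)C=O | starting material
5 | ethyl (2E)-2-(2-cyanoethyl)-4,4-dimethoxybut-2-enoate | CCOC(=O)/C(CCC#N)=C/C(OC)OC | intermediate
6 | (4E)-4-(hydroxymethyl)-6,6-dimethoxyhex-4-enal | O=CCC/C(CO)=C\C(OC)OC | intermediate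
7 | (R)-glycidol | OC[C@@H]1CO1 | starting material
8 | triethyl{[(2S)-oxiran-2-yl]methoxy}silane | CC[Si](CC)(CC)OC[C@@H]1CO1 | intermediate
9 | diethyl [(5S)-2-oxo-5-{[(triethylsilyl)oxy]methyl}oxolan-3-yl]phosphonate (C3 epimers) | O=C1O[C@H](CO[Si](CC)(CC)CC)CC1P(=O)(OCC)OCC | intermediate
10 | (3E,5S)-3-[(4E)-4-(hydroxymethyl)-6,6-dimethoxyhex-4-en-1-ylidene]-5-{[(triethylsilyl)oxy]methyl}oxolan-2-one | O=C1O[C@H](CO[Si](CC)(CC)CC)C/C1=C\CC/C(CO)=C\C(OC)OC | intermediate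
11 | (3E,5S)-3-[(4E)-4-({[tert-butyl(diphenyl)silyl]oxy}methyl)-6,6-dimethoxyhex-4-en-1-ylidene]-5-{[(triethylsilyl)oxy]methyl}oxolan-2-one | O=C1O[C@H](CO[Si](CC)(CC)CC)C/C1=C\CC/C(CO[Si](c2ccccc2)(c2ccccc2)C(C)(C)C)=C\C(OC)OC | intermediate
12 | (2S,4E,8E)-8-({[tert-butyl(diphenyl)silyl]oxy}methyl)-4-(hydroxymethyl)-10,10-dimethoxy-1-[(triethylsilyl)oxy]deca-4,8-dien-2-ol | OC/C(C[C@H](O)CO[Si](CC)(CC)CC)=C/CC/C(CO[Si](c1ccccc1)(c1ccccc1)C(C)(C)C)=C\C(OC)OC | intermediate
13 | 3-methylbutanoyl chloride (isovaleryl chloride) | CC(C)CC(=O)Cl | starting material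
14 | (2S,4E,8E)-4-({[tert-butyl(dimethyl)silyl]oxy}methyl)-8-({[tert-butyl(diphenyl)silyl]oxy}methyl)-10,10-dimethoxy-1-[(triethylsilyl)oxy]deca-4,8-dien-2-ol | CC(C)(C)[Si](C)(C)OC/C(C[C@H](O)CO[Si](CC)(CC)CC)=C/CC/C(CO[Si](c1ccccc1)(c1ccccc1)C(C)(C)C)=C\C(OC)OC | intermediate
15 | (2S,4E,8E)-4-({[tert-butyl(dimethyl)silyl]oxy}methyl)-8-({[tert-butyl(diphenyl)silyl]oxy}methyl)-10,10-dimethoxy-1-[(triethylsilyl)oxy]deca-4,8-dien-2-yl 3-methylbutanoate | CC(C)(C)[Si](C)(C)OC/C(C[C@H](OC(=O)CC(C)C)CO[Si](CC)(CC)CC)=C/CC/C(CO[Si](c1ccccc1)(c1ccccc1)C(C)(C)C)=C\C(OC)OC | intermediate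
16 | (2S,4E,8E)-4-({[tert-butyl(dimethyl)silyl]oxy}methyl)-8-({[tert-butyl(diphenyl)silyl]oxy}methyl)-10,10-dimethoxy-1-oxodeca-4,8-dien-2-yl 3-methylbutanoate | CC(C)(C)[Si](C)(C)OC/C(C[C@H](OC(=O)CC(C)C)C=O)=C/CC/C(CO[Si](c1ccccc1)(c1ccccc1)C(C)(C)C)=C\C(OC)OC | intermediate
17 | methyl propiolate | C#CC(=O)OC | starting material
18 | methyl 2-(diisobutylalumanyl)prop-2-enoate | C=C(C(=O)OC)[Al](CC(C)C)CC(C)C | intermediate
19 | methyl (4S,6E,10E)-6-({[tert-butyl(dimethyl)silyl]oxy}methyl)-10-({[tert-butyl(diphenyl)silyl]oxy}methyl)-3-hydroxy-12,12-dimethoxy-2-methylidene-4-[(3-methylbutanoyl)oxy]dodeca-6,10-dienoate (C3 epimers) | CC(C)(C)[Si](C)(C)OC/C(C[C@H](OC(=O)CC(C)C)C(O)C(=C)C(=O)OC)=C/CC/C(CO[Si](c1ccccc1)(c1ccccc1)C(C)(C)C)=C\C(OC)OC | intermediate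
20 | methyl (2Z,4S,6E,10E)-2-(bromomethyl)-6-({[tert-butyl(dimethyl)silyl]oxy}methyl)-10-({[tert-butyl(diphenyl)silyl]oxy}methyl)-12,12-dimethoxy-4-[(3-methylbutanoyl)oxy]dodeca-2,6,10-trienoate | CC(C)(C)[Si](C)(C)OC/C(C[C@H](OC(=O)CC(C)C)/C=C(\CBr)C(=O)OC)=C/CC/C(CO[Si](c1ccccc1)(c1ccccc1)C(C)(C)C)=C\C(OC)OC | intermediate
21 | methyl (2Z,4S,6E,10E)-2-(bromomethyl)-10-({[tert-butyl(diphenyl)silyl]oxy}methyl)-6-(hydroxymethyl)-4-[(3-methylbutanoyl)oxy]-12-oxododeca-2,6,10-trienoate | OC/C(C[C@H](OC(=O)CC(C)C)/C=C(\CBr)C(=O)OC)=C/CC/C(CO[Si](c1ccccc1)(c1ccccc1)C(C)(C)C)=C\C=O | intermediate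
22 | methyl 2-[(1S,2S,3E,7E,10S)-4-({[tert-butyl(diphenyl)silyl]oxy}methyl)-2-hydroxy-8-(hydroxymethyl)-10-[(3-methylbutanoyl)oxy]cyclodeca-3,7-dien-1-yl]prop-2-enoate | COC(=O)C(=C)[C@H]1[C@@H](O)/C=C(/CO[Si](c2ccccc2)(c2ccccc2)C(C)(C)C)CC/C=C(/CO)C[C@@H]1OC(=O)CC(C)C | intermediate
23 | (3aR,4S,6E,10E,11aS)-10-({[tert-butyl(diphenyl)silyl]oxy}methyl)-6-(hydroxymethyl)-3-methylidene-2-oxo-2,3,3a,4,5,8,9,11a-octahydrocyclodeca[b]furan-4-yl 3-methylbutanoate | C=C1C(=O)O[C@H]2/C=C(/CO[Si](c3ccccc3)(c3ccccc3)C(C)(C)C)CC/C=C(/CO)C[C@H](OC(=O)CC(C)C)[C@@H]12 | intermediate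
24 | (3aR,4S,6E,10E,11aS)-10-({[tert-butyl(diphenyl)silyl]oxy}methyl)-6-formyl-3-methylidene-2-oxo-2,3,3a,4,5,8,9,11a-octahydrocyclodeca[b]furan-4-yl 3-methylbutanoate | C=C1C(=O)O[C@H]2/C=C(/CO[Si](c3ccccc3)(c3ccccc3)C(C)(C)C)CC/C=C(/C=O)C[C@H](OC(=O)CC(C)C)[C@@H]12 | intermediate
25 | (3aR,4S,6E,10E,11aS)-6-formyl-10-(hydroxymethyl)-3-methylidene-2-oxo-2,3,3a,4,5,8,9,11a-octahydrocyclodeca[b]furan-4-yl 3-methylbutanoate | C=C1C(=O)O[C@H]2/C=C(/CO)CC/C=C(/C=O)C[C@H](OC(=O)CC(C)C)[C@@H]12 | target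

**Step count and risks**

Total steps: 15. Longest linear sequence: 13 (steps 1–3 and 6–15; steps 4–5 are the side branch).

Steps most likely to fail:

Step 13 (macrocyclisation). The ten-membered ring closure competes with oligomerisation and with protonolysis of the allylindium in water. The face selectivity relative to C8 is also not secured by precedent; an open-chain model would put the C9 chain, not the ester, anti to the forming bond. Fallback, setting out from 20 and coming back at 23: the bromide is borylated (B2pin2, Pd2(dba)3 cat., DMSO, rt) to the allyl pinacol boronate F1. Treatment with 1 M HCl in THF unmasks the aldehyde and the C14 alcohol to give the formyl boronate F2. Heating F2 at 2 mM in toluene (80 °C) brings about a neutral intramolecular allylboration through a closed chair, with no metal alkoxide and no protodemetalation. The borate ester lactonises on aqueous work-up to 23.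

Step 11 (acrylate installation). The 2-acyloxy aldehyde 16 can epimerise at C8, and adduct 19 can undergo a 1,2-acyl shift between O8 and O7. Fallback, setting out from 12 and coming back at 20: the ester is introduced only after the allylic bromide exists. Diol 12 is silylated in one pot (t-BuMe2SiCl, then Et3SiOTf and 2,6-lutidine) to the tris-silyl ether F3. Swern oxidation touches only the primary triethylsilyl ether and gives the 2-silyloxy aldehyde F4. Vinylalumination with 17 gives the adduct F5, and NBS/Me2S gives the bromide F6. HF·pyridine buffered with pyridine at −10 °C removes the secondary triethylsilyl group to give the alcohol F7. Acylation of F7 with 13 and 2,6-lutidine gives 20.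

Step 6 (alkylidene lactone geometry). Phosphono-lactone olefinations can give E/Z mixtures. Fallback, setting out from 9 and 6 and coming back at 10: the C1=C10 bond is made by cross-metathesis instead. Phosphonate 9 with aqueous formaldehyde and K2CO3 gives the α-methylene lactone F8. Aldehyde 6 with Ph3P=CH2 (2.2 equiv) gives the terminal alkene F9. Cross-metathesis of F8 with F9 (second-generation Hoveyda–Grubbs catalyst, CH2Cl2, 40 °C) gives the thermodynamically favoured E-alkylidene lactone 10.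

**Further compounds**

F1 | step 13 | methyl (2E,4S,6E,10E)-6-({[tert-butyl(dimethyl)silyl]oxy}methyl)-10-({[tert-butyl(diphenyl)silyl]oxy}methyl)-12,12-dimethoxy-4-[(3-methylbutanoyl)oxy]-2-[(4,4,5,5-tetramethyl-1,3,2-dioxaborolan-2-yl)methyl]dodeca-2,6,10-trienoate | CC(C)(C)[Si](C)(C)OC/C(C[C@H](OC(=O)CC(C)C)/C=C(\CB1OC(C)(C)C(C)(C)O1)C(=O)OC)=C/CC/C(CO[Si](c1ccccc1)(c1ccccc1)C(C)(C)C)=C\C(OC)OC
F2 | step 13 | methyl (2E,4S,6E,10E)-10-({[tert-butyl(diphenyl)silyl]oxy}methyl)-6-(hydroxymethyl)-4-[(3-methylbutanoyl)oxy]-12-oxo-2-[(4,4,5,5-tetramethyl-1,3,2-dioxaborolan-2-yl)methyl]dodeca-2,6,10-trienoate | OC/C(C[C@H](OC(=O)CC(C)C)/C=C(\CB1OC(C)(C)C(C)(C)O1)C(=O)OC)=C/CC/C(CO[Si](c1ccccc1)(c1ccccc1)C(C)(C)C)=C\C=O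
F3 | step 11 | (2S,4E,8E)-4-({[tert-butyl(dimethyl)silyl]oxy}methyl)-8-({[tert-butyl(diphenyl)silyl]oxy}methyl)-10,10-dimethoxy-1,2-bis[(triethylsilyl)oxy]deca-4,8-diene | CC(C)(C)[Si](C)(C)OC/C(C[C@H](O[Si](CC)(CC)CC)CO[Si](CC)(CC)CC)=C/CC/C(CO[Si](c1ccccc1)(c1ccccc1)C(C)(C)C)=C\C(OC)OC
F4 | step 11 | (2S,4E,8E)-4-({[tert-butyl(dimethyl)silyl]oxy}methyl)-8-({[tert-butyl(diphenyl)silyl]oxy}methyl)-10,10-dimethoxy-2-[(triethylsilyl)oxy]deca-4,8-dienal | CC(C)(C)[Si](C)(C)OC/C(C[C@H](O[Si](CC)(CC)CC)C=O)=C/CC/C(CO[Si](c1ccccc1)(c1ccccc1)C(C)(C)C)=C\C(OC)OC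
F5 | step 11 | methyl (4S,6E,10E)-6-({[tert-butyl(dimethyl)silyl]oxy}methyl)-10-({[tert-butyl(diphenyl)silyl]oxy}methyl)-3-hydroxy-12,12-dimethoxy-2-methylidene-4-[(triethylsilyl)oxy]dodeca-6,10-dienoate (C3 epimers) | CC(C)(C)[Si](C)(C)OC/C(C[C@H](O[Si](CC)(CC)CC)C(O)C(=C)C(=O)OC)=C/CC/C(CO[Si](c1ccccc1)(c1ccccc1)C(C)(C)C)=C\C(OC)OC
F6 | step 11 | methyl (2Z,4S,6E,10E)-2-(bromomethyl)-6-({[tert-butyl(dimethyl)silyl]oxy}methyl)-10-({[tert-butyl(diphenyl)silyl]oxy}methyl)-12,12-dimethoxy-4-[(triethylsilyl)oxy]dodeca-2,6,10-trienoate | CC(C)(C)[Si](C)(C)OC/C(C[C@H](O[Si](CC)(CC)CC)/C=C(\CBr)C(=O)OC)=C/CC/C(CO[Si](c1ccccc1)(c1ccccc1)C(C)(C)C)=C\C(OC)OC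
F7 | step 11 | methyl (2Z,4S,6E,10E)-2-(bromomethyl)-6-({[tert-butyl(dimethyl)silyl]oxy}methyl)-10-({[tert-butyl(diphenyl)silyl]oxy}methyl)-4-hydroxy-12,12-dimethoxydodeca-2,6,10-trienoate | CC(C)(C)[Si](C)(C)OC/C(C[C@H](O)/C=C(\CBr)C(=O)OC)=C/CC/C(CO[Si](c1ccccc1)(c1ccccc1)C(C)(C)C)=C\C(OC)OC
F8 | step 6 | (5S)-3-methylidene-5-{[(triethylsilyl)oxy]methyl}oxolan-2-one | O=C1O[C@H](CO[Si](CC)(CC)CC)CC1=C
F9 | step 6 | (2E)-2-(but-3-en-1-yl)-4,4-dimethoxybut-2-en-1-ol | C=CCC/C(CO)=C\C(OC)OC
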